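## Retrosynthetic overview

- **Feature:** the labile 12Z trisubstituted alkene. Its vinyl carbon C14 lies five atoms from the 8α oxygen, so O8–C8–C9–C11–C12–C13–C14 can be closed as a seven-membered ring. The ring is fused through the two equatorial bonds of ring B, and only the cis alkene fits in it.
- **Late stage:** target 22 ⇒ (desilylation, O6 acetylation, C14 methylenation, partial reduction) Z-lactone 18 ⇒ (ring-closing metathesis, C12=C13) 9-allyl 8-O-methacrylate 17.
- **Oxygenation:** 17 ⇒ 9-allyl 8α-hydroxy-7-ketone 9. O6 comes from an α-face Rubottom oxidation and the 7β-OH from axial hydride delivery.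
- **Early stage:** 9 ⇒ Δ8(17) diene 5 (C7 allylic oxidation, directed epoxidation, hydride opening rebuild C7/C8) ⇒ (+)-sclareolide 1 (lactol, Wittig, dehydration).
- **Ring order:** rings A and B arrive with 1, and its γ-lactone is opened in step 2. The only ring built is the temporary seven-membered lactone, formed in step 14 and opened in steps 15–16.

Key step: step 14

Remark on the chemistry: labdane numbering is used throughout. Commercial (+)-sclareolide (3aR,5aS,9aS,9bR) is assumed; it already has the C5, C9 and C10 configuration of the target. All bicyclic compounds keep its core: trans-decalin, 4,4-dimethyl, 5α-H, 10β-CH3, 9α-H with the side chain 9β (equatorial).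

## Route

Step 1
Reactants: 1 (+)-sclareolide
Product: 2 sclareolide lactol (8α,12-epoxy-13,14,15,16-tetranorlabdan-12-ol, anomeric mixture)
Conditions: DIBAL-H (1.2 equiv), CH2Cl2, −78 °C; Rochelle salt
Reagents that add atoms: none
Why: DIBAL-H partial reduction of a lactone: the tetrahedral aluminate is stable at −78 °C and gives the lactol only on work-up, and no stereocentre of the core is touched.

Step 2
Reactants: 2 sclareolide lactol; 3 methyltriphenylphosphonium bromide
Product: 4 14,15,16-trinorlabd-12-en-8α-ol (9β-allyl, 8α-OH, 8β-CH3)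
Conditions: 3, KOt-Bu, THF, 0 °C → reflux
Reagents that add atoms: methyltriphenylphosphonium bromide (3), C[P+](c1ccccc1)(c1ccccc1)c1ccccc1.[Br-]
Why: Wittig methylenation of a lactol: the ylide traps the hydroxy aldehyde tautomer, which turns C12 into the terminal alkene of the C9 allyl group and releases the 8α-hydroxyl without touching C8 or C9.

Step 3
Reactants: 4 14,15,16-trinorlabd-12-en-8α-ol
Product: 5 14,15,16-trinorlabda-8(17),12-diene (8-methylene, 9β-allyl)
Conditions: SOCl2, pyridine, CH2Cl2, −78 °C
Reagents that add atoms: none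
Why: Chlorosulfite E2 dehydration: the equatorial C8–O bond is anti-periplanar only to ring C–C bonds and to a C–H of the freely rotating C17 methyl, so loss of a C17 proton to the exocyclic Δ8(17) alkene should dominate over Δ7 and Δ8(9), and minor isomers, if formed, are removed by chromatography after step 4.

Step 4
Reactants: 5 14,15,16-trinorlabda-8(17),12-diene
Product: 6 14,15,16-trinorlabda-8(17),12-dien-7α-ol (axial 7α-OH)
Conditions: SeO2 (cat.), t-BuOOH, CH2Cl2, 0 °C → rt
Reagents that add atoms: selenium dioxide (oxygen carrier), O=[Se]=O; tert-butyl hydroperoxide (terminal oxidant), CC(C)(C)OO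
Why: Riley-type allylic oxidation run catalytically (ene reaction, then [2,3]-sigmatropic shift): the 1,1-disubstituted alkene is far more nucleophilic than the monosubstituted one, the ring CH2 at C7 reacts before the hindered C9 methine, and oxygen is delivered along the axial π lobe on the α face, which sets the transient 7α-carbinol.

Step 5
Reactants: 6 14,15,16-trinorlabda-8(17),12-dien-7α-ol
Product: 7 8α,17-epoxy-14,15,16-trinorlabd-12-en-7α-ol (epoxide oxygen α, C17 β)
Conditions: VO(acac)2 (cat.), t-BuOOH, toluene, 0 °C → rt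
Reagents that add atoms: tert-butyl hydroperoxide, CC(C)(C)OO
Why: Vanadium-catalysed hydroxyl-directed epoxidation: only the allylic-alcohol alkene binds to the metal peroxide, and the axial 7α-O–V tether delivers oxygen to the α face, which is also the face away from the axial C20 methyl, so C8 is set with oxygen α and C17 β.

Step 6
Reactants: 7 8α,17-epoxy-14,15,16-trinorlabd-12-en-7α-ol
Product: 8 14,15,16-trinorlabd-12-ene-7α,8α-diol
Conditions: LiAlH4, THF, 0 → 50 °C
Reagents that add atoms: none
Why: Hydride opening of an epoxide by SN2 attack at the primary C17: the C8–O bond is not broken, so the 8α-hydroxyl and 8β-methyl of the target result, and a Payne shift is ruled out because O7 and the epoxide oxygen are cis.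

Step 7
Reactants: 8 14,15,16-trinorlabd-12-ene-7α,8α-diol
Product: 9 8α-hydroxy-14,15,16-trinorlabd-12-en-7-one
Conditions: IBX, DMSO, rt
Reagents that add atoms: none
Why: IBX oxidation: a secondary–tertiary 1,2-diol is taken to the α-ketol without C–C cleavage, the tertiary alcohol and the alkene being inert at room temperature.

Step 8
Reactants: 9 8α-hydroxy-14,15,16-trinorlabd-12-en-7-one
Product: 10 7,8α-bis(trimethylsilyloxy)-14,15,16-trinorlabda-6,12-diene
Conditions: TMSOTf, Et3N, CH2Cl2, 0 °C → rt
Reagents that add atoms: trimethylsilyl triflate, C[Si](C)(C)OS(=O)(=O)C(F)(F)F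
Why: Soft enolisation and silylation with TMSOTf/Et3N: C8 is fully substituted, so the silyl enol ether can form only towards C6, and the tertiary alcohol is capped at the same time, which shuts off α-ketol rearrangement.

Step 9
Reactants: 10 7,8α-bis(trimethylsilyloxy)-14,15,16-trinorlabda-6,12-diene
Product: 12 6α,8α-dihydroxy-14,15,16-trinorlabd-12-en-7-one, via bis-TMS ketol 11 (not isolated)
Conditions: m-CPBA (1.05 equiv), CH2Cl2, −20 °C; then 1 M HCl, THF, 0 °C
Reagents that add atoms: m-chloroperbenzoic acid, O=C(OO)c1cccc(Cl)c1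
Why: Rubottom oxidation: the electron-rich silyl enol ether is epoxidised much faster than the terminal alkene and from the α face, because the axial methyls C17, C19 and C20 cover the β face, and silyl migration gives the equatorial 6α-silyloxy ketone whose two TMS groups fall off in dilute acid.

Step 10
Reactants: 12 6α,8α-dihydroxy-14,15,16-trinorlabd-12-en-7-one
Product: 13 6α-acetoxy-8α-hydroxy-14,15,16-trinorlabd-12-en-7-one
Conditions: Ac2O, pyridine, DMAP (cat.), CH2Cl2, 0 °C → rt
Reagents that add atoms: acetic anhydride, CC(=O)OC(C)=O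
Why: DMAP-catalysed acetylation: only the secondary 6α-hydroxyl is acylated at room temperature, the tertiary 8α-hydroxyl stays free, and the acetate marks O6 apart from the O7 that is made next.

Step 11
Reactants: 13 6α-acetoxy-8α-hydroxy-14,15,16-trinorlabd-12-en-7-one
Product: 14 6α-acetoxy-14,15,16-trinorlabd-12-ene-7β,8α-diol
Conditions: NaBH4, CeCl3·7H2O, MeOH–THF, −78 → −40 °C
Reagents that add atoms: none
Why: Luche reduction: hydride adds along the axial trajectory on the α face (the β face is flanked by the axial C17 methyl), which sets the equatorial 7β-alcohol, and the cold, nearly neutral cerium medium holds back an O6 to O7 acetyl shift.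

Step 12
Reactants: 14 6α-acetoxy-14,15,16-trinorlabd-12-ene-7β,8α-diol
Product: 15 6α-acetoxy-7β-(triethylsilyloxy)-14,15,16-trinorlabd-12-en-8α-ol
Conditions: TESOTf (1.1 equiv), 2,6-lutidine, CH2Cl2, −78 °C
Reagents that add atoms: triethylsilyl triflate, CC[Si](CC)(CC)OS(=O)(=O)C(F)(F)F
Why: Silyl triflate silylation with a non-nucleophilic base: with about one equivalent at −78 °C the secondary 7β-hydroxyl reacts before the tertiary 8α-hydroxyl, and no alkoxide is formed that could move the acetate.

Step 13
Reactants: 15 6α-acetoxy-7β-(triethylsilyloxy)-14,15,16-trinorlabd-12-en-8α-ol; 16 methacryloyl chloride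
Product: 17 6α-acetoxy-7β-(triethylsilyloxy)-14,15,16-trinorlabd-12-en-8α-yl methacrylate (9-allyl 8-O-methacrylate)
Conditions: 16, DMAP, i-Pr2NEt, BHT (cat.), ClCH2CH2Cl, 60 °C
Reagents that add atoms: methacryloyl chloride (16), C=C(C)C(=O)Cl
Why: DMAP-mediated acylation through the N-acylpyridinium salt: the equatorial tertiary 8α-hydroxyl of labdanes accepts acid chlorides in the presence of amine bases, it is the only free hydroxyl left, and working without a metal alkoxide avoids a TES shift from O7 to O8.

Step 14
Reactants: 17 9-allyl 8-O-methacrylate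
Product: 18 6α-acetoxy-7β-(triethylsilyloxy)-15-norlabd-12Z-en-14,8α-olide (seven-membered α-methyl-α,β-unsaturated lactone)
Conditions: Hoveyda–Grubbs II (10 mol %), 1,4-benzoquinone (20 mol %), toluene (2 mM), 90 °C, Ar sparge
Reagents that add atoms: none
Why: The ruthenium alkylidene first exchanges with the unhindered monosubstituted alkene of the allyl group, the C12 alkylidene so formed adds to the methacrylate C=C by [2+2] cycloaddition, and cycloreversion of the metallacyclobutane creates C12=C13 and hands on a Ru methylidene, so ethylene is the only co-product. This is ring-closing olefin metathesis of a methacrylate ester to an α-methyl unsaturated lactone, a known reaction type. The ring closed is the seven-membered oxepinone O8–C8–C9–C11–C12–C13–C14, made by joining two chain ends that ring B holds gauche and close together in trans-diequatorial positions. No stereocentre is formed; the only new stereo-element is the alkene, and a ring of this size can hold only C11 and C14 cis, which becomes the 12Z geometry once C14 is the vinyl carbon. The step needs ring closure to win over allyl–allyl homodimerisation and over allyl-to-propenyl migration, which is secured by high dilution, removal of ethylene, the reversibility of homodimer formation, a methacrylate that does not homodimerise, and benzoquinone as scavenger of Ru–H species. The acetate and the TES ether are inert to the catalyst.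

Step 15
Reactants: 18 seven-membered Z-lactone
Product: 19 7β-(triethylsilyloxy)-15-norlabd-12Z-ene-14,8α-lactol-6α-ol (seven-membered lactol, C14 epimers, O6 free)
Conditions: DIBAL-H (3.5 equiv), CH2Cl2, −78 °C; Rochelle salt; used crude
Reagents that add atoms: none
Why: DIBAL-H partial reduction of an α,β-unsaturated lactone (1,2-addition, aluminate stable at −78 °C), with two further equivalents cleaving the acetate reductively so that O6 is bared without a separate step, while the Z-enal stays tied to O8 as the seven-membered lactol.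

Step 16
Reactants: 19 seven-membered lactol; 3 methyltriphenylphosphonium bromide
Product: 20 7β-(triethylsilyloxy)labda-12Z,14-diene-6α,8α-diol
Conditions: 3 (4.0 equiv), KOt-Bu (3.6 equiv), THF, 0 °C; then 19, −78 → 0 °C
Reagents that add atoms: methyltriphenylphosphonium bromide (3), C[P+](c1ccccc1)(c1ccccc1)c1ccccc1.[Br-]
Why: Wittig methylenation of a lactol: the ylide traps the Z-hydroxy enal tautomer faster than it can isomerise, and making the ylide with less KOt-Bu than phosphonium salt leaves t-BuOH and phosphonium ion as proton sources, so that no free alkoxide builds up that could add O8 to C12 (oxa-Michael) or move the TES group to O6.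

Step 17
Reactants: 20 7β-(triethylsilyloxy)labda-12Z,14-diene-6α,8α-diol
Product: 21 6α-acetoxy-7β-(triethylsilyloxy)labda-12Z,14-dien-8α-ol
Conditions: Ac2O, pyridine, DMAP, CH2Cl2, rt
Reagents that add atoms: acetic anhydride, CC(=O)OC(C)=O
Why: DMAP-catalysed acetylation: O7 is silylated and O8 is tertiary, so only the secondary 6α-hydroxyl is acylated.

Step 18
Reactants: 21 6α-acetoxy-7β-(triethylsilyloxy)labda-12Z,14-dien-8α-ol
Product: 22 6α-acetoxylabda-12Z,14-diene-7β,8α-diol (CNP0138393.1)
Conditions: HF·pyridine, pyridine, THF, 0 °C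
Reagents that add atoms: none
Why: Fluoride desilylation with pyridine-buffered HF: the TES ether is cleaved under weakly acidic conditions that neither move the acetate to O7 nor protonate the diene, which would invite ether formation with O8.

## Compound list

1 | (+)-sclareolide | O=C1C[C@H]2[C@](C)(O1)CC[C@H]3C(C)(C)CCC[C@@]32C | starting material
2 | sclareolide lactol | OC1C[C@H]2[C@](C)(O1)CC[C@H]3C(C)(C)CCC[C@@]32C | intermediate
3 | methyltriphenylphosphonium bromide | C[P+](c1ccccc1)(c1ccccc1)c1ccccc1.[Br-] | starting material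
4 | 14,15,16-trinorlabd-12-en-8α-ol | C=CC[C@H]1[C@](C)(O)CC[C@H]2C(C)(C)CCC[C@@]21C | intermediate
5 | 14,15,16-trinorlabda-8(17),12-diene | C=CC[C@H]1C(=C)CC[C@H]2C(C)(C)CCC[C@@]21C | intermediate
6 | 14,15,16-trinorlabda-8(17),12-dien-7α-ol | C=CC[C@H]1C(=C)[C@H](O)C[C@H]2C(C)(C)CCC[C@@]21C | intermediate
7 | 8α,17-epoxy-14,15,16-trinorlabd-12-en-7α-ol | C=CC[C@H]1[C@]3(OC3)[C@H](O)C[C@H]2C(C)(C)CCC[C@@]21C | intermediate
8 | 14,15,16-trinorlabd-12-ene-7α,8α-diol | C=CC[C@H]1[C@](C)(O)[C@H](O)C[C@H]2C(C)(C)CCC[C@@]21C | intermediate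
9 | 8α-hydroxy-14,15,16-trinorlabd-12-en-7-one | C=CC[C@H]1[C@](C)(O)C(=O)C[C@H]2C(C)(C)CCC[C@@]21C | intermediate
10 | 7,8α-bis(trimethylsilyloxy)-14,15,16-trinorlabda-6,12-diene | C=CC[C@H]1[C@](C)(O[Si](C)(C)C)C(O[Si](C)(C)C)=C[C@H]2C(C)(C)CCC[C@@]21C | intermediate
11 | 6α,8α-bis(trimethylsilyloxy)-14,15,16-trinorlabd-12-en-7-one (bis-TMS ketol, not isolated) | C=CC[C@H]1[C@](C)(O[Si](C)(C)C)C(=O)[C@H](O[Si](C)(C)C)[C@H]2C(C)(C)CCC[C@@]21C | intermediate
12 | 6α,8α-dihydroxy-14,15,16-trinorlabd-12-en-7-one | C=CC[C@H]1[C@](C)(O)C(=O)[C@H](O)[C@H]2C(C)(C)CCC[C@@]21C | intermediate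
13 | 6α-acetoxy-8α-hydroxy-14,15,16-trinorlabd-12-en-7-one | C=CC[C@H]1[C@](C)(O)C(=O)[C@H](OC(C)=O)[C@H]2C(C)(C)CCC[C@@]21C | intermediate
14 | 6α-acetoxy-14,15,16-trinorlabd-12-ene-7β,8α-diol | C=CC[C@H]1[C@](C)(O)[C@@H](O)[C@H](OC(C)=O)[C@H]2C(C)(C)CCC[C@@]21C | intermediate
15 | 6α-acetoxy-7β-(triethylsilyloxy)-14,15,16-trinorlabd-12-en-8α-ol | C=CC[C@H]1[C@](C)(O)[C@@H](O[Si](CC)(CC)CC)[C@H](OC(C)=O)[C@H]2C(C)(C)CCC[C@@]21C | intermediate
16 | methacryloyl chloride | C=C(C)C(=O)Cl | starting material
17 | 9-allyl 8-O-methacrylate, 6-acetate, 7-TES ether (metathesis precursor) | C=CC[C@H]1[C@](C)(OC(=O)C(C)=C)[C@@H](O[Si](CC)(CC)CC)[C@H](OC(C)=O)[C@H]2C(C)(C)CCC[C@@]21C | intermediate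
18 | seven-membered Z-unsaturated lactone (15-norlabd-12Z-en-14,8α-olide, 6-acetate, 7-TES ether) | C/C1=C/C[C@H]2[C@](C)(OC1=O)[C@@H](O[Si](CC)(CC)CC)[C@H](OC(C)=O)[C@H]3C(C)(C)CCC[C@@]32C | intermediate
19 | seven-membered lactol, 6α-OH, 7-TES ether | C/C1=C/C[C@H]2[C@](C)(OC1O)[C@@H](O[Si](CC)(CC)CC)[C@H](O)[C@H]3C(C)(C)CCC[C@@]32C | intermediate
20 | 7β-(triethylsilyloxy)labda-12Z,14-diene-6α,8α-diol | C=C/C(C)=C\C[C@H]1[C@](C)(O)[C@@H](O[Si](CC)(CC)CC)[C@H](O)[C@H]2C(C)(C)CCC[C@@]21C | intermediate
21 | 6α-acetoxy-7β-(triethylsilyloxy)labda-12Z,14-dien-8α-ol | C=C/C(C)=C\C[C@H]1[C@](C)(O)[C@@H](O[Si](CC)(CC)CC)[C@H](OC(C)=O)[C@H]2C(C)(C)CCC[C@@]21C | intermediate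
22 | 6α-acetoxylabda-12Z,14-diene-7β,8α-diol (CNP0138393.1) | C=C/C(C)=C\C[C@H]1[C@](C)(O)[C@@H](O)[C@H](OC(C)=O)[C@H]2C(C)(C)CCC[C@@]21C | target

## Step count and risks

Total step count: 18. Longest linear sequence: 18 steps, from 1.

**1. Step 14 (ring-closing metathesis).**
- What may go wrong: the C12 alkylidene may fail to engage the hindered, electron-poor 1,1-disubstituted alkene of a tertiary ester, which must first turn into its less favoured ring-forming conformer. Oligomerisation through the allyl ends or migration of the allyl double bond would then take over.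
- Fallback: sets out from 15 and comes back at 18. It forms the same C12=C13 bond and the same ring by olefination.
- Alcohol 15 is esterified with 2-(diethoxyphosphoryl)propanoic acid (DCC, DMAP, CH2Cl2). This acylation runs through a small phosphono ketene, which suits hindered alcohols, and gives the 8-O-(2-phosphonopropanoate) F1.
- Lemieux–Johnson cleavage of the allyl group (OsO4 cat., NaIO4, 2,6-lutidine, dioxane–water) gives the C12 aldehyde F2.
- An intramolecular Horner–Wadsworth–Emmons reaction under Masamune–Roush conditions (LiCl, DBU, MeCN, high dilution) closes the seven-membered ring, which again allows only the cis alkene, to give 18.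

**2. Step 13 (O8 methacryloylation).**
- What may go wrong: acylation of the tertiary hydroxyl, wedged between the 7-OTES group and the allyl group, may be so slow that polymerisation of the acid chloride or loss or shift of the TES group at 60 °C overtakes it.
- Fallback: sets out from 13 and comes back at 18. Acylation and ring closure are run at the ketone level, where C7 is trigonal and carries no silyl ether.
- Compound 13 is acylated with 16 (DMAP, i-Pr2NEt, CH2Cl2) to the keto methacrylate F3.
- Metathesis under the conditions of step 14 gives the keto lactone F4.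
- Luche reduction (NaBH4, CeCl3, MeOH, −78 °C) from the α face gives the 7β-hydroxy lactone F5. Its acyl group cannot move to O7 without expanding to an eight-membered ring.
- TESOTf/2,6-lutidine then gives 18.

**3. Step 16 (methylenation of the lactol).**
- What may go wrong: once the lactol opens, O8 may add to C12 of the enal (five-membered ether by oxa-Michael addition), the enal may drift from Z to E, or base may shift the TES group from O7 to O6.
- Fallback: sets out from 19 and comes back at 22. It replaces the ylide by a Peterson-type sequence with weakly nucleophilic magnesium alkoxides.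
- Excess (trimethylsilyl)methylmagnesium chloride (THF, −78 → 0 °C) adds 1,2 to the aldehyde tautomer to give the β-hydroxysilane F6.
- Ac2O/pyridine/DMAP acetylates the two secondary hydroxyls O6 and O14 to give the diacetate F7.
- TBAF buffered with AcOH (THF, 0 °C → rt) triggers fluoride-induced 1,2-elimination of the β-acetoxysilane, which forms C14=C15, and removes the TES group in the same operation, giving 22.

## Further compounds

F1 | step 14 | 6α-acetoxy-7β-(triethylsilyloxy)-14,15,16-trinorlabd-12-en-8α-yl 2-(diethoxyphosphoryl)propanoate | C=CC[C@H]1[C@](C)(OC(=O)C(C)P(=O)(OCC)OCC)[C@@H](O[Si](CC)(CC)CC)[C@H](OC(C)=O)[C@H]2C(C)(C)CCC[C@@]21C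
F2 | step 14 | C12 aldehyde of F1 (13,14,15,16-tetranorlabdan-12-al, 8-O-phosphonopropanoate) | O=CC[C@H]1[C@](C)(OC(=O)C(C)P(=O)(OCC)OCC)[C@@H](O[Si](CC)(CC)CC)[C@H](OC(C)=O)[C@H]2C(C)(C)CCC[C@@]21C
F3 | step 13 | 6α-acetoxy-7-oxo-14,15,16-trinorlabd-12-en-8α-yl methacrylate | C=CC[C@H]1[C@](C)(OC(=O)C(C)=C)C(=O)[C@H](OC(C)=O)[C@H]2C(C)(C)CCC[C@@]21C
F4 | step 13 | 6α-acetoxy-7-oxo-15-norlabd-12Z-en-14,8α-olide | C/C1=C/C[C@H]2[C@](C)(OC1=O)C(=O)[C@H](OC(C)=O)[C@H]3C(C)(C)CCC[C@@]32C
F5 | step 13 | 6α-acetoxy-7β-hydroxy-15-norlabd-12Z-en-14,8α-olide | C/C1=C/C[C@H]2[C@](C)(OC1=O)[C@@H](O)[C@H](OC(C)=O)[C@H]3C(C)(C)CCC[C@@]32C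
F6 | step 16 | 15-(trimethylsilyl)-7β-(triethylsilyloxy)labd-12Z-ene-6α,8α,14-triol (C14 epimers) | C[Si](C)(C)CC(O)/C(C)=C\C[C@H]1[C@](C)(O)[C@@H](O[Si](CC)(CC)CC)[C@H](O)[C@H]2C(C)(C)CCC[C@@]21C
F7 | step 16 | 6α,14-diacetoxy-15-(trimethylsilyl)-7β-(triethylsilyloxy)labd-12Z-en-8α-ol (C14 epimers) | C[Si](C)(C)CC(OC(C)=O)/C(C)=C\C[C@H]1[C@](C)(O)[C@@H](O[Si](CC)(CC)CC)[C@H](OC(C)=O)[C@H]2C(C)(C)CCC[C@@]21C
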